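**Plan**
- Retrosynthesis: the quinone (ring B) is cut at the bond joining its two methoxy-bearing carbons, then the pyran O1–C2 bond (Mitsunobu), then the C3=C4 bond and lactone of a 3-furylcoumarin (Perkin), and last the furan C3–CH2 bond (cross-coupling).
- Enabling feature: in ring B the two C–OMe atoms (C2, C3) sit between the carbonyl carbons (C1, C4), which are joined by the C5=C6 alkene. The six ring carbons are therefore the chain MeOCH2–C(=O)–C=C–C(=O)–CH2OMe of a ring-opened 2,5-bis(methoxymethyl)furan, whose bis-enol ether is a hexatriene ending in the two CH(OMe) carbons; the two arms are identical, so no regiochemical question arises.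
- Forward order: ring A is bought as a salicylaldehyde; the furan acid (steps 1–4) and the aldehyde (5–6) are joined as a coumarin (7), which is converted to the 2H-chromene (8–9) and hydrogenated (10). The furan is then opened (11) and enolised (12), ring B is closed last and aromatised (13), then unmasked and oxidised to the quinone (14).
- Stereochemistry: the single stereocentre, C3 of the chroman, is set as S by catalyst-controlled iridium asymmetric hydrogenation of the chromene C3=C4 bond and is not touched afterwards.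

Key step: step 13

Assumption: the phosphinooxazoline ligand enantiomer is taken to be the one that delivers the (3S)-chroman; the facial sense of this hydrogenation cannot be predicted with certainty for a furyl-substituted chromene.

**Step 1**
Reactants: 1 2,5-bis(hydroxymethyl)furan
Product: 2 2,5-bis(methoxymethyl)furan
Conditions: NaH (2.4 equiv), MeI (2.6 equiv), THF, 0 °C to rt
Reagents that add atoms: iodomethane, CI
Why: Williamson etherification of both primary furfuryl alkoxides with a methyl halide should be clean because the substrate has no other acidic or electrophilic site.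

**Step 2**
Reactants: 2 2,5-bis(methoxymethyl)furan
Product: 3 3-bromo-2,5-bis(methoxymethyl)furan
Conditions: NBS (1.0 equiv), DMF, −20 to 0 °C, dark
Reagents that add atoms: N-bromosuccinimide, O=C1CCC(=O)N1Br
Why: Electrophilic aromatic bromination of an electron-rich furan whose α-positions are blocked and whose two β-positions are equivalent should give one monobromide, the polar solvent and darkness suppressing radical bromination of the CH2OMe arms.

**Step 3**
Reactants: 3 3-bromo-2,5-bis(methoxymethyl)furan
Product: 4 ethyl 2-[2,5-bis(methoxymethyl)furan-3-yl]acetate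
Conditions: BrZnCH2CO2Et (1.5 equiv, made from BrCH2CO2Et and Zn in THF), Pd2(dba)3 (2 mol %), XPhos (8 mol %), THF, 60 °C
Reagents that add atoms: ethyl bromoacetate, CCOC(=O)CBr (used as its zinc reagent)
Why: Palladium-catalysed Negishi-type coupling of a Reformatsky reagent with a heteroaryl bromide (α-arylation of a zinc ester enolate) runs under neutral conditions that the furfuryl ethers tolerate and puts the CH2CO2Et arm on the furan β-carbon.

**Step 4**
Reactants: 4 ethyl 2-[2,5-bis(methoxymethyl)furan-3-yl]acetate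
Product: 5 2-[2,5-bis(methoxymethyl)furan-3-yl]acetic acid
Conditions: LiOH·H2O, THF/MeOH/H2O, rt; then 1 M HCl to pH 4, 0 °C
Reagents that add atoms: lithium hydroxide, [Li+].[OH-]
Why: Saponification of an unhindered ethyl ester, with the acidification kept cold and only to pH 4 so that the acid-labile furfuryl ethers survive.

**Step 5**
Reactants: 6 2-hydroxy-3,4-dimethoxybenzaldehyde
Product: 8 2,5-dihydroxy-3,4-dimethoxybenzaldehyde, via aryl potassium sulfate 7 (not isolated)
Conditions: K2S2O8, aq. NaOH, 0 °C to rt; then aq. HCl, 80 °C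
Reagents that add atoms: potassium peroxodisulfate, [K+].[K+].[O-]S(=O)(=O)OOS(=O)(=O)[O-]
Why: Elbs persulfate oxidation: the phenoxide attacks a peroxide oxygen through its free para carbon (C5), and acid hydrolysis of the aryl sulfate should give the hydroquinone aldehyde.

**Step 6**
Reactants: 8 2,5-dihydroxy-3,4-dimethoxybenzaldehyde
Product: 9 2-hydroxy-3,4-dimethoxy-5-[(triisopropylsilyl)oxy]benzaldehyde
Conditions: TIPSCl (1.05 equiv), imidazole, DMF, 0 °C
Reagents that add atoms: chlorotriisopropylsilane, CC(C)[Si](Cl)(C(C)C)C(C)C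
Why: Silylation with a bulky chlorosilane should be selective for the 5-OH, because the 2-OH is hydrogen-bonded to the formyl group and flanked by a methoxy group; the 2-OH stays free for step 7.

**Step 7**
Reactants: 5 2-[2,5-bis(methoxymethyl)furan-3-yl]acetic acid; 9 2-hydroxy-3,4-dimethoxy-5-[(triisopropylsilyl)oxy]benzaldehyde
Product: 10 3-[2,5-bis(methoxymethyl)furan-3-yl]-7,8-dimethoxy-6-[(triisopropylsilyl)oxy]-2H-chromen-2-one
Conditions: Ac2O, Et3N, 110 °C
Reagents that add atoms: none
Why: Perkin–Oglialoro condensation: the mixed anhydride of the arylacetic acid acylates the phenol and its activated CH2 condenses with the ortho formyl group, giving the 3-substituted coumarin with loss of two molecules of water, the aryl silyl ether being stable to Ac2O/Et3N.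

**Step 8**
Reactants: 10 3-[2,5-bis(methoxymethyl)furan-3-yl]-7,8-dimethoxy-6-[(triisopropylsilyl)oxy]-2H-chromen-2-one
Product: 11 (2Z)-2-[2,5-bis(methoxymethyl)furan-3-yl]-3-{2-hydroxy-3,4-dimethoxy-5-[(triisopropylsilyl)oxy]phenyl}prop-2-en-1-ol
Conditions: i-Bu2AlH (4 equiv), CH2Cl2, −78 to 0 °C; aq. KNaC4H4O6 work-up
Reagents that add atoms: none
Why: Excess i-Bu2AlH reduces the lactone through the lactol to the allylic alcohol and phenol without touching the trisubstituted alkene, whose Z geometry (aryl cis to CH2OH) is inherited from the ring.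

**Step 9**
Reactants: 11 (2Z)-2-[2,5-bis(methoxymethyl)furan-3-yl]-3-{2-hydroxy-3,4-dimethoxy-5-[(triisopropylsilyl)oxy]phenyl}prop-2-en-1-ol
Product: 12 3-[2,5-bis(methoxymethyl)furan-3-yl]-7,8-dimethoxy-6-[(triisopropylsilyl)oxy]-2H-chromene
Conditions: PPh3, DIAD, THF, 0 °C to rt
Reagents that add atoms: none
Why: Intramolecular Mitsunobu etherification: the phenol, the only acidic OH, displaces the activated primary allylic alcohol in a 6-exo-tet closure that only the Z-alkene allows, giving the 2H-chromene.

**Step 10**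
Reactants: 12 3-[2,5-bis(methoxymethyl)furan-3-yl]-7,8-dimethoxy-6-[(triisopropylsilyl)oxy]-2H-chromene
Product: 13 (3S)-3-[2,5-bis(methoxymethyl)furan-3-yl]-7,8-dimethoxy-6-[(triisopropylsilyl)oxy]chromane
Conditions: H2 (50 bar), [Ir(cod)(t-Bu-PHOX)][B(C6H3(CF3)2)4] (2 mol %; the ligand antipode that gives 3S), CH2Cl2, rt
Reagents that add atoms: none
Why: Iridium phosphinooxazoline-catalysed asymmetric hydrogenation of an unfunctionalised trisubstituted cyclic aryl alkene, a reaction type used for 2H-chromenes, adds H2 to one face of C3=C4 under catalyst control and so sets C3 as S, while the trisubstituted furan and the aryl silyl ether are not reduced.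

**Step 11**
Reactants: 13 (3S)-3-[2,5-bis(methoxymethyl)furan-3-yl]-7,8-dimethoxy-6-[(triisopropylsilyl)oxy]chromane
Product: 15 (3Z)-1,6-dimethoxy-3-{(3S)-7,8-dimethoxy-6-[(triisopropylsilyl)oxy]chroman-3-yl}hex-3-ene-2,5-dione, via furan endoperoxide 14 (not isolated)
Conditions: O2, tetraphenylporphyrin (cat.), visible light, CH2Cl2, −78 °C; then Me2S, −78 °C to rt
Reagents that add atoms: dioxygen, O=O
Why: Singlet oxygen adds [4+2] across C2/C5 of the electron-rich furan, and reduction of the O–O bond with Me2S at low temperature unravels the endoperoxide to the cis-enedione, the Z geometry being fixed by the ring it came from; the fully substituted, silylated ring A should not react with singlet oxygen.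

**Step 12**
Reactants: 15 (3Z)-1,6-dimethoxy-3-{(3S)-7,8-dimethoxy-6-[(triisopropylsilyl)oxy]chroman-3-yl}hex-3-ene-2,5-dione
Product: 16 (1Z,3Z,5Z)-2,5-bis[(tert-butyldimethylsilyl)oxy]-1,6-dimethoxy-3-{(3S)-7,8-dimethoxy-6-[(triisopropylsilyl)oxy]chroman-3-yl}hexa-1,3,5-triene
Conditions: TBSOTf (2.5 equiv), i-Pr2NEt (3.5 equiv), CH2Cl2, −78 to −20 °C; pentane work-up, Et3N-deactivated silica
Reagents that add atoms: tert-butyldimethylsilyl triflate, CC(C)(C)[Si](C)(C)OS(=O)(=O)C(F)(F)F
Why: Soft enolisation: each ketone, activated by the silyl triflate, is deprotonated by the hindered amine at its CH2OMe group (the only α-hydrogens of the enedione), giving Z-enol ethers with methoxy cis to silyloxy, while low temperature and a non-nucleophilic base should avoid conjugate addition, Z/E isomerisation and removal of the hindered methine hydrogen at C3 of the chroman.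

**Step 13**
Reactants: 16 (1Z,3Z,5Z)-2,5-bis[(tert-butyldimethylsilyl)oxy]-1,6-dimethoxy-3-{(3S)-7,8-dimethoxy-6-[(triisopropylsilyl)oxy]chroman-3-yl}hexa-1,3,5-triene
Product: 18 (3S)-3-{2,5-bis[(tert-butyldimethylsilyl)oxy]-3,4-dimethoxyphenyl}-7,8-dimethoxy-6-[(triisopropylsilyl)oxy]chromane, via cis-dimethoxycyclohexadiene 17 (not isolated)
Conditions: PhMe, 2,4,6-collidine (0.2 equiv), 120 °C, sealed tube; then DDQ (1.05 equiv), 2,4,6-collidine, CH2Cl2, −40 to 0 °C
Reagents that add atoms: none
Why: On heating, the triene adopts its s-cis,s-cis conformer and undergoes a thermal disrotatory 6π-electrocyclisation that joins its two methoxy-bearing termini (the future C2 and C3 of ring B) to give cyclohexa-1,3-diene 17; DDQ then abstracts hydride from a doubly activated CH(OMe) (allylic and α to oxygen) and the cation loses the neighbouring proton, giving the hydroquinone bis-silyl ether 18. The closest known reaction type is the electrocyclisation/dehydrogenation of 2-silyloxyhexa-1,3,5-trienes to arenes, applied here to a 2,5-bis(silyloxy)triene derived from a cis-enedione. The six-membered carbocycle closes in a six-electron disrotatory mode; the central Z-alkene comes from the furan and both terminal methoxy groups lie outside (Z-enol ethers), so only hydrogens rotate inward. The two sp3 centres formed are cis by orbital symmetry and are erased on aromatisation, so no lasting stereocentre is made, and C3 of the chroman, whose hydrogen lies trans to the diene arm and cannot shift, is untouched. The step needs dehydrogenation to win over loss of methanol from 17, which the collidine-buffered acid-free medium and low-temperature DDQ should secure, and it needs 17 to react before the benzylic C4–H of the chroman, which the much greater hydride-donor ability of the bis(silyloxy)diene should secure; regioselectivity is not at stake because both termini are equivalent CH(OMe) carbons.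

**Step 14**
Reactants: 18 (3S)-3-{2,5-bis[(tert-butyldimethylsilyl)oxy]-3,4-dimethoxyphenyl}-7,8-dimethoxy-6-[(triisopropylsilyl)oxy]chromane
Product: 20 5-[(3S)-6-hydroxy-7,8-dimethoxychroman-3-yl]-2,3-dimethoxy-1,4-benzoquinone (target), via hydroquinone 19 (not isolated)
Conditions: n-Bu4NF (3.5 equiv), AcOH (4 equiv), THF, 0 °C to rt, Ar; then air, EtOAc/aq. NaHCO3, rt
Reagents that add atoms: none
Why: Acetic acid-buffered fluoride cleaves the three aryl silyl ethers without exposing the product to strong base, and the electron-rich 2,3-dimethoxyhydroquinone, whose oxidation potential lies well below that of the ring A monophenol, should then be oxidised by air to the quinone, the dioxygen ending as water.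

**Compound list**
1 | 2,5-bis(hydroxymethyl)furan | OCc1ccc(CO)o1 | starting material
2 | 2,5-bis(methoxymethyl)furan | COCc1ccc(COC)o1 | intermediate
3 | 3-bromo-2,5-bis(methoxymethyl)furan | COCc1cc(Br)c(COC)o1 | intermediate
4 | ethyl 2-[2,5-bis(methoxymethyl)furan-3-yl]acetate | CCOC(=O)Cc1cc(COC)oc1COC | intermediate
5 | 2-[2,5-bis(methoxymethyl)furan-3-yl]acetic acid | OC(=O)Cc1cc(COC)oc1COC | intermediate
6 | 2-hydroxy-3,4-dimethoxybenzaldehyde | COc1ccc(C=O)c(O)c1OC | starting material
7 | potassium 5-formyl-4-hydroxy-2,3-dimethoxyphenyl sulfate (formed in the flask, not isolated) | COc1c(OS(=O)(=O)[O-])cc(C=O)c(O)c1OC.[K+] | intermediate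
8 | 2,5-dihydroxy-3,4-dimethoxybenzaldehyde | COc1c(O)cc(C=O)c(O)c1OC | intermediate
9 | 2-hydroxy-3,4-dimethoxy-5-[(triisopropylsilyl)oxy]benzaldehyde | COc1c(O[Si](C(C)C)(C(C)C)C(C)C)cc(C=O)c(O)c1OC | intermediate
10 | 3-[2,5-bis(methoxymethyl)furan-3-yl]-7,8-dimethoxy-6-[(triisopropylsilyl)oxy]-2H-chromen-2-one | O=C1Oc2c(OC)c(OC)c(O[Si](C(C)C)(C(C)C)C(C)C)cc2C=C1c1cc(COC)oc1COC | intermediate
11 | (2Z)-2-[2,5-bis(methoxymethyl)furan-3-yl]-3-{2-hydroxy-3,4-dimethoxy-5-[(triisopropylsilyl)oxy]phenyl}prop-2-en-1-ol | OC/C(c1cc(COC)oc1COC)=C\c1cc(O[Si](C(C)C)(C(C)C)C(C)C)c(OC)c(OC)c1O | intermediate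
12 | 3-[2,5-bis(methoxymethyl)furan-3-yl]-7,8-dimethoxy-6-[(triisopropylsilyl)oxy]-2H-chromene | COCc1cc(C2=Cc3cc(O[Si](C(C)C)(C(C)C)C(C)C)c(OC)c(OC)c3OC2)c(COC)o1 | intermediate
13 | (3S)-3-[2,5-bis(methoxymethyl)furan-3-yl]-7,8-dimethoxy-6-[(triisopropylsilyl)oxy]chromane | COCc1cc([C@H]2COc3c(OC)c(OC)c(O[Si](C(C)C)(C(C)C)C(C)C)cc3C2)c(COC)o1 | intermediate
14 | 1,4-bis(methoxymethyl)-5-{(3S)-7,8-dimethoxy-6-[(triisopropylsilyl)oxy]chroman-3-yl}-2,3,7-trioxabicyclo[2.2.1]hept-5-ene (furan endoperoxide, bridgehead configuration undefined, not isolated) | COCC12OOC(COC)(O1)C=C2[C@H]3COc4c(OC)c(OC)c(O[Si](C(C)C)(C(C)C)C(C)C)cc4C3 | intermediate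
15 | (3Z)-1,6-dimethoxy-3-{(3S)-7,8-dimethoxy-6-[(triisopropylsilyl)oxy]chroman-3-yl}hex-3-ene-2,5-dione | COCC(=O)/C=C(\C(=O)COC)[C@H]1COc2c(OC)c(OC)c(O[Si](C(C)C)(C(C)C)C(C)C)cc2C1 | intermediate
16 | (1Z,3Z,5Z)-2,5-bis[(tert-butyldimethylsilyl)oxy]-1,6-dimethoxy-3-{(3S)-7,8-dimethoxy-6-[(triisopropylsilyl)oxy]chroman-3-yl}hexa-1,3,5-triene | CO/C=C(O[Si](C)(C)C(C)(C)C)/C=C(\C(O[Si](C)(C)C(C)(C)C)=C\OC)[C@H]1COc2c(OC)c(OC)c(O[Si](C(C)C)(C(C)C)C(C)C)cc2C1 | intermediate
17 | cis-5,6-dimethoxy-1,4-bis[(tert-butyldimethylsilyl)oxy]-2-{(3S)-7,8-dimethoxy-6-[(triisopropylsilyl)oxy]chroman-3-yl}cyclohexa-1,3-diene (both cis diastereomers, ring centres undefined, not isolated) | COC1C(OC)C(O[Si](C)(C)C(C)(C)C)=C([C@H]2COc3c(OC)c(OC)c(O[Si](C(C)C)(C(C)C)C(C)C)cc3C2)C=C1O[Si](C)(C)C(C)(C)C | intermediate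
18 | (3S)-3-{2,5-bis[(tert-butyldimethylsilyl)oxy]-3,4-dimethoxyphenyl}-7,8-dimethoxy-6-[(triisopropylsilyl)oxy]chromane | COc1c(OC)c(O[Si](C)(C)C(C)(C)C)c([C@H]2COc3c(OC)c(OC)c(O[Si](C(C)C)(C(C)C)C(C)C)cc3C2)cc1O[Si](C)(C)C(C)(C)C | intermediate
19 | (3S)-3-(2,5-dihydroxy-3,4-dimethoxyphenyl)-7,8-dimethoxychroman-6-ol (not isolated) | COc1c(OC)c(O)c([C@H]2COc3c(OC)c(OC)c(O)cc3C2)cc1O | intermediate
20 | 5-[(3S)-6-hydroxy-7,8-dimethoxychroman-3-yl]-2,3-dimethoxycyclohexa-2,5-diene-1,4-dione (CNP0302517.1) | COC1=C(OC)C(=O)C([C@H]2COc3c(cc(O)c(OC)c3OC)C2)=CC1=O | target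

**Totals**
Total step count: 14. Longest linear sequence: 12 steps (steps 1–4 and 7–14, from compound 1).

**Steps most likely to fail**

Step 13. The ring closure may need temperatures at which the ring-closed diene loses methanol before the oxidant is added, so that one of the two methoxy groups is lost on aromatisation. The closure may also be slowed by crowding between the chromanyl group and the neighbouring silyloxy group. The fallback sets out from 16 and returns at 20; it makes the same bond oxidatively instead of pericyclically. Treating 16 with Ag2O in DMSO at rt (silver oxide-mediated oxidative coupling of silyl enol ethers to 1,4-diketones, here intramolecular) should give 2-{(3S)-7,8-dimethoxy-6-[(triisopropylsilyl)oxy]chroman-3-yl}-5,6-dimethoxycyclohex-2-ene-1,4-dione F1. This should enolise to (3S)-3-(2,5-dihydroxy-3,4-dimethoxyphenyl)-7,8-dimethoxy-6-[(triisopropylsilyl)oxy]chromane F2, which excess Ag2O oxidises to 5-{(3S)-7,8-dimethoxy-6-[(triisopropylsilyl)oxy]chroman-3-yl}-2,3-dimethoxy-1,4-benzoquinone F3. n-Bu4NF/AcOH in THF at 0 °C then frees the ring A phenol to give 20.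

Step 10. Facial selectivity may be poor or the catalyst may be inhibited: the CH2OMe arm next to the coupling position of the furan and its ether oxygens may lower the enantioselectivity or bind the cationic iridium. The fallback sets out from 11 and returns at 13. The open-chain (Z)-allylic alcohol 11 is hydrogenated under hydroxyl direction with Ru(OAc)2((S)-BINAP) (or its antipode, whichever gives the S centre), H2, MeOH, to give (2S)-2-[2,5-bis(methoxymethyl)furan-3-yl]-3-{2-hydroxy-3,4-dimethoxy-5-[(triisopropylsilyl)oxy]phenyl}propan-1-ol F4. Mitsunobu ring closure (PPh3, DIAD, THF) then gives 13 without touching the stereocentre.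

Step 5. Conversion may be low and over-oxidation may occur: the persulfate reaction of an electron-rich salicylaldehyde can stop early, the hydroquinone formed can be oxidised further and polymerise, and the formyl group can suffer in hot alkali. The fallback sets out from 6 and returns at 8. Radical para-oxidation with Fremy's salt, (KSO3)2NO, in KH2PO4-buffered water/acetone (Teuber oxidation, para position free) should give 2-formyl-5,6-dimethoxy-1,4-benzoquinone F5, which Na2S2O4 in water/EtOAc reduces to 8.

**Further compounds**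
F1 | step 13 | 2-{(3S)-7,8-dimethoxy-6-[(triisopropylsilyl)oxy]chroman-3-yl}-5,6-dimethoxycyclohex-2-ene-1,4-dione | COC1C(OC)C(=O)C([C@H]2COc3c(OC)c(OC)c(O[Si](C(C)C)(C(C)C)C(C)C)cc3C2)=CC1=O
F2 | step 13 | (3S)-3-(2,5-dihydroxy-3,4-dimethoxyphenyl)-7,8-dimethoxy-6-[(triisopropylsilyl)oxy]chromane | COc1c(OC)c(O)c([C@H]2COc3c(OC)c(OC)c(O[Si](C(C)C)(C(C)C)C(C)C)cc3C2)cc1O
F3 | step 13 | 5-{(3S)-7,8-dimethoxy-6-[(triisopropylsilyl)oxy]chroman-3-yl}-2,3-dimethoxy-1,4-benzoquinone | COC1=C(OC)C(=O)C([C@H]2COc3c(OC)c(OC)c(O[Si](C(C)C)(C(C)C)C(C)C)cc3C2)=CC1=O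
F4 | step 10 | (2S)-2-[2,5-bis(methoxymethyl)furan-3-yl]-3-{2-hydroxy-3,4-dimethoxy-5-[(triisopropylsilyl)oxy]phenyl}propan-1-ol | OC[C@@H](Cc1cc(O[Si](C(C)C)(C(C)C)C(C)C)c(OC)c(OC)c1O)c1cc(COC)oc1COC
F5 | step 5 | 2-formyl-5,6-dimethoxy-1,4-benzoquinone | O=CC1=CC(=O)C(OC)=C(OC)C1=O
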